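**Plan**

- Retrosynthesis: the three benzyl groups and the ring B dioxolane come off last; the ring A C3–CHO bond is cut next. Ring A is then opened at C1–C2 and C5–C6 to an aryl but-2-ynoate and a 1,3-dioxygenated butadiene. Finally the ynoate acyl–O bond and, on ring B, C5–O (through C5–Br) and C3–CHO are cut back to orsellinic acid.
- Enabling feature: in ring A (C1 acyl-bearing carbon, C2 OH, C3 CHO, C4 OMe, C5 H, C6 CH3) the methyl-bearing C6 and the carboxyl-bearing C1 are neighbours, so they are the two alkyne carbons of a but-2-ynoate. C2–C5, with oxygen on C2 and C4, is a 1,3-dimethoxy-1-silyloxybutadiene, so the crowded inter-ring ester can be made while the acyl part is still a slim alkyne.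
- Forward: ring B is elaborated first from orsellinic acid (benzyl ester, C3 formylation, C5 bromination, O-benzylation, acetal, bromide to phenol). Its C5 phenol is acylated with but-2-ynoic acid, ring A is built on that ester by [4+2] cycloaddition and aromatization, and ring A C3 is formylated before deprotection.
- Stereochemistry: the target has no stereocentre; only regiochemistry must be controlled (orientation of the cycloaddition, ortho-selectivity of the two formylations).

Key step: step 9

Remark: both rings are numbered as orsellinates (C1 carries the carboxyl carbon, C6 the methyl group).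

**Route**

Step 1
Reactants: 1 orsellinic acid (2,4-dihydroxy-6-methylbenzoic acid)
Product: 2 benzyl orsellinate (benzyl 2,4-dihydroxy-6-methylbenzoate)
Conditions: BnBr, KHCO3, DMF, rt
Reagents that add atoms: benzyl bromide, BrCc1ccccc1
Why: SN2 O-alkylation of the carboxylate; hydrogencarbonate ionises only the carboxylic acid, so the phenols should stay free.

Step 2
Reactants: 2 benzyl orsellinate
Product: 3 benzyl haematommate (benzyl 3-formyl-2,4-dihydroxy-6-methylbenzoate)
Conditions: Cl2CHOMe, TiCl4, CH2Cl2, −20 → 0 °C; then ice-cold aq. HCl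
Reagents that add atoms: dichloromethyl methyl ether, COC(Cl)Cl (formyl carbon); water, O (formyl oxygen, on hydrolysis of the α-chloro ether)
Why: Rieche formylation; C3 lies ortho to both titanium-bound phenoxide oxygens and is the more enolic carbon of the chelated 2-hydroxybenzoate, the position at which orsellinates are formylated in Gattermann-type reactions, and any minor C5 isomer should be separable.

Step 3
Reactants: 3 benzyl haematommate
Product: 4 benzyl 5-bromo-3-formyl-2,4-dihydroxy-6-methylbenzoate
Conditions: NBS, MeCN, 0 °C → rt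
Reagents that add atoms: N-bromosuccinimide, O=C1CCC(=O)N1Br
Why: Electrophilic aromatic bromination at the only free ring carbon C5, which is ortho to the C4 hydroxyl and para to the C2 hydroxyl.

Step 4
Reactants: 4 benzyl 5-bromo-3-formyl-2,4-dihydroxy-6-methylbenzoate
Product: 5 benzyl 2,4-bis(benzyloxy)-5-bromo-3-formyl-6-methylbenzoate
Conditions: BnBr, K2CO3, Bu4NI (cat.), DMF, 60 °C
Reagents that add atoms: benzyl bromide, BrCc1ccccc1
Why: Williamson etherification; both chelated phenols are acidic enough for carbonate, and warming with iodide catalysis should overcome the flanking substituents.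

Step 5
Reactants: 5 benzyl 2,4-bis(benzyloxy)-5-bromo-3-formyl-6-methylbenzoate
Product: 6 benzyl 2,4-bis(benzyloxy)-5-bromo-3-(1,3-dioxolan-2-yl)-6-methylbenzoate
Conditions: HOCH2CH2OH, p-TsOH (cat.), PhMe, reflux, Dean–Stark
Reagents that add atoms: ethylene glycol, OCCO
Why: Acid-catalysed acetalization with azeotropic removal of water masks the aldehyde against organolithium and diene; the doubly ortho-substituted benzyl ester is too hindered to transesterify.

Step 6
Reactants: 6 benzyl 2,4-bis(benzyloxy)-5-bromo-3-(1,3-dioxolan-2-yl)-6-methylbenzoate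
Product: 8 benzyl 2,4-bis(benzyloxy)-3-(1,3-dioxolan-2-yl)-5-hydroxy-6-methylbenzoate, via lithium aryltrimethoxyborate 7 (not isolated)
Conditions: n-BuLi, THF, −78 °C; B(OMe)3, −78 → 0 °C; then 30% H2O2, 0 °C → rt
Reagents that add atoms: hydrogen peroxide, OO (the new phenolic oxygen); trimethyl borate, COB(OC)OC (boron and methoxy groups of intermediate 7 only)
Why: Bromine–lithium exchange at −78 °C should outrun addition to the doubly ortho-flanked benzyl ester, the aryllithium is trapped as the borate, and peroxide triggers the 1,2-aryl shift from boron to oxygen (borylation–oxidation of an aryl halide to a phenol).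

Step 7
Reactants: 8 benzyl 2,4-bis(benzyloxy)-3-(1,3-dioxolan-2-yl)-5-hydroxy-6-methylbenzoate; 9 but-2-ynoic acid
Product: 10 benzyl 2,4-bis(benzyloxy)-5-(but-2-ynoyloxy)-3-(1,3-dioxolan-2-yl)-6-methylbenzoate
Conditions: DCC, DMAP (cat.), CH2Cl2, 0 °C → rt
Reagents that add atoms: none
Why: Steglich esterification; the linear four-carbon acid is a slim acyl donor for the phenol flanked by benzyloxy and methyl, and low DMAP loading at 0 °C should limit alkyne-to-allene isomerization.

Step 8
Reactants: 11 methyl (E)-3-methoxybut-2-enoate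
Product: 12 (1Z)-1,3-dimethoxy-1-[(trimethylsilyl)oxy]buta-1,3-diene
Conditions: LiN(i-Pr)2, THF, −78 °C; then Me3SiCl, −78 °C → rt
Reagents that add atoms: chlorotrimethylsilane, C[Si](C)(C)Cl
Why: γ-Deprotonation of the β-methoxy enoate gives the extended dienolate, which is silylated on oxygen (silyl ketene acetal formation) to the Brassard-type diene, used freshly distilled.

Step 9
Reactants: 10 benzyl 2,4-bis(benzyloxy)-5-(but-2-ynoyloxy)-3-(1,3-dioxolan-2-yl)-6-methylbenzoate; 12 (1Z)-1,3-dimethoxy-1-[(trimethylsilyl)oxy]buta-1,3-diene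
Product: 15 benzyl 2,4-bis(benzyloxy)-3-(1,3-dioxolan-2-yl)-5-[(2-hydroxy-4-methoxy-6-methylbenzoyl)oxy]-6-methylbenzoate, via cyclohexa-1,4-diene cycloadduct 13 (not isolated), via ring A trimethylsilyl ether 14 (not isolated)
Conditions: 12 (3 equiv), PhMe, 110 °C, sealed tube; then Bu4NF, AcOH, THF, 0 °C
Reagents that add atoms: none
Why: Diene 12 is a vinylogous silyl ketene acetal whose nucleophilic CH2 terminus bonds to the methyl-bearing β-carbon of the electron-poor aryl ynoate 10 while its ketene acetal carbon bonds to the α-carbon, an asynchronous thermal [4+2] cycloaddition of the known type between Brassard-type dienes and acetylenic esters. Ring A closes as a six-membered carbocycle by intermolecular [4+2] cycloaddition, forming C1–C2 and C5–C6 in one operation and giving the cyclohexa-1,4-diene ketal 13. Loss of methanol across the ketal carbon and the ring CH2 aromatizes 13 to silyl ether 14, and buffered fluoride removes the silyl group and collapses any surviving ketal through its dienone tautomer, so the hydroxyl ends at C2 and the enol ether methoxy at C4 by construction. No stereocentre results, because the ketal carbon of 13 forms as a racemate and is flattened on aromatization. The selectivity needed is regiochemical (methyl on C6, hydroxyl on C2), and it is secured by the matched polarity of the diene CH2 terminus and the ynoate β-carbon, with the aryl ester making the dienophile more electron-poor than an alkyl but-2-ynoate. The dioxolane, the benzyl ethers and the hindered benzyl ester should be inert to neutral heating and to acetic acid-buffered fluoride.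

Step 10
Reactants: 15 benzyl 2,4-bis(benzyloxy)-3-(1,3-dioxolan-2-yl)-5-[(2-hydroxy-4-methoxy-6-methylbenzoyl)oxy]-6-methylbenzoate
Product: 17 benzyl 2,4-bis(benzyloxy)-3-formyl-5-[(3-formyl-2-hydroxy-4-methoxy-6-methylbenzoyl)oxy]-6-methylbenzoate, via ring A formylated dioxolane 16 (not isolated)
Conditions: MgCl2, Et3N, (CH2O)n, MeCN, reflux; then 2 M HCl, THF, rt
Reagents that add atoms: paraformaldehyde (as formaldehyde), C=O (ring A formyl group); water, O (oxygen of the ring B aldehyde)
Why: Magnesium-mediated ortho-formylation of a phenol (Casnati–Skattebøl reaction) delivers formaldehyde from the ring A magnesium phenoxide only to its free ortho carbon C3, a second formaldehyde oxidizes the hydroxymethyl stage to the aldehyde without touching benzyl groups or the hindered esters, and the aqueous acid then hydrolyses the dioxolane.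

Step 11
Reactants: 17 benzyl 2,4-bis(benzyloxy)-3-formyl-5-[(3-formyl-2-hydroxy-4-methoxy-6-methylbenzoyl)oxy]-6-methylbenzoate
Product: 18 3-formyl-5-[(3-formyl-2-hydroxy-4-methoxy-6-methylbenzoyl)oxy]-2,4-dihydroxy-6-methylbenzoic acid
Conditions: H2 (1 atm), 10% Pd/C, EtOAc, rt, stopped after uptake of three equivalents
Reagents that add atoms: none
Why: Catalytic hydrogenolysis cleaves the benzyl ester and both benzyl aryl ethers; the two aldehydes, chelated by ortho hydroxyls once these are unmasked, should be reduced far more slowly than the benzylic C–O bonds.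

**Compound list**

1 | orsellinic acid (2,4-dihydroxy-6-methylbenzoic acid) | Cc1cc(O)cc(O)c1C(=O)O | starting material
2 | benzyl 2,4-dihydroxy-6-methylbenzoate | Cc1cc(O)cc(O)c1C(=O)OCc1ccccc1 | intermediate
3 | benzyl 3-formyl-2,4-dihydroxy-6-methylbenzoate | Cc1cc(O)c(C=O)c(O)c1C(=O)OCc1ccccc1 | intermediate
4 | benzyl 5-bromo-3-formyl-2,4-dihydroxy-6-methylbenzoate | Cc1c(Br)c(O)c(C=O)c(O)c1C(=O)OCc1ccccc1 | intermediate
5 | benzyl 2,4-bis(benzyloxy)-5-bromo-3-formyl-6-methylbenzoate | Cc1c(Br)c(OCc2ccccc2)c(C=O)c(OCc2ccccc2)c1C(=O)OCc1ccccc1 | intermediate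
6 | benzyl 2,4-bis(benzyloxy)-5-bromo-3-(1,3-dioxolan-2-yl)-6-methylbenzoate | Cc1c(Br)c(OCc2ccccc2)c(C2OCCO2)c(OCc2ccccc2)c1C(=O)OCc1ccccc1 | intermediate
7 | lithium {2,4-bis(benzyloxy)-5-[(benzyloxy)carbonyl]-3-(1,3-dioxolan-2-yl)-6-methylphenyl}trimethoxyborate | [Li+].CO[B-](OC)(OC)c1c(C)c(C(=O)OCc2ccccc2)c(OCc2ccccc2)c(C2OCCO2)c1OCc1ccccc1 | intermediate (not isolated)
8 | benzyl 2,4-bis(benzyloxy)-3-(1,3-dioxolan-2-yl)-5-hydroxy-6-methylbenzoate | Cc1c(O)c(OCc2ccccc2)c(C2OCCO2)c(OCc2ccccc2)c1C(=O)OCc1ccccc1 | intermediate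
9 | but-2-ynoic acid | CC#CC(=O)O | starting material
10 | benzyl 2,4-bis(benzyloxy)-5-(but-2-ynoyloxy)-3-(1,3-dioxolan-2-yl)-6-methylbenzoate | CC#CC(=O)Oc1c(C)c(C(=O)OCc2ccccc2)c(OCc2ccccc2)c(C2OCCO2)c1OCc1ccccc1 | intermediate
11 | methyl (E)-3-methoxybut-2-enoate | CO/C(C)=C/C(=O)OC | starting material
12 | (1Z)-1,3-dimethoxy-1-[(trimethylsilyl)oxy]buta-1,3-diene | C=C(OC)/C=C(/OC)O[Si](C)(C)C | intermediate
13 | benzyl 2,4-bis(benzyloxy)-3-(1,3-dioxolan-2-yl)-5-({4,6-dimethoxy-2-methyl-6-[(trimethylsilyl)oxy]cyclohexa-1,4-diene-1-carbonyl}oxy)-6-methylbenzoate (racemic at the ketal carbon) | COC1=CC(OC)(O[Si](C)(C)C)C(C(=O)Oc2c(C)c(C(=O)OCc3ccccc3)c(OCc3ccccc3)c(C3OCCO3)c2OCc2ccccc2)=C(C)C1 | intermediate (not isolated)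
14 | benzyl 2,4-bis(benzyloxy)-3-(1,3-dioxolan-2-yl)-5-({4-methoxy-2-methyl-6-[(trimethylsilyl)oxy]benzoyl}oxy)-6-methylbenzoate | COc1cc(C)c(C(=O)Oc2c(C)c(C(=O)OCc3ccccc3)c(OCc3ccccc3)c(C3OCCO3)c2OCc2ccccc2)c(O[Si](C)(C)C)c1 | intermediate (not isolated)
15 | benzyl 2,4-bis(benzyloxy)-3-(1,3-dioxolan-2-yl)-5-[(2-hydroxy-4-methoxy-6-methylbenzoyl)oxy]-6-methylbenzoate | COc1cc(C)c(C(=O)Oc2c(C)c(C(=O)OCc3ccccc3)c(OCc3ccccc3)c(C3OCCO3)c2OCc2ccccc2)c(O)c1 | intermediate
16 | benzyl 2,4-bis(benzyloxy)-3-(1,3-dioxolan-2-yl)-5-[(3-formyl-2-hydroxy-4-methoxy-6-methylbenzoyl)oxy]-6-methylbenzoate | COc1cc(C)c(C(=O)Oc2c(C)c(C(=O)OCc3ccccc3)c(OCc3ccccc3)c(C3OCCO3)c2OCc2ccccc2)c(O)c1C=O | intermediate (not isolated)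
17 | benzyl 2,4-bis(benzyloxy)-3-formyl-5-[(3-formyl-2-hydroxy-4-methoxy-6-methylbenzoyl)oxy]-6-methylbenzoate | COc1cc(C)c(C(=O)Oc2c(C)c(C(=O)OCc3ccccc3)c(OCc3ccccc3)c(C=O)c2OCc2ccccc2)c(O)c1C=O | intermediate
18 | 3-formyl-5-[(3-formyl-2-hydroxy-4-methoxy-6-methylbenzoyl)oxy]-2,4-dihydroxy-6-methylbenzoic acid | COc1cc(C)c(C(=O)Oc2c(C)c(C(=O)O)c(O)c(C=O)c2O)c(O)c1C=O | target

**Totals**

Total step count: 11. Longest linear sequence: 10 steps (steps 1–7 and 9–11, from orsellinic acid); step 8 is a one-step side branch.

**Steps most likely to fail**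

Step 9. The β-methyl ynoate may add so slowly that thermal decomposition or adventitious hydrolysis of the diene wins, or the adduct may aromatize incompletely. The fallback forms the inter-ring ester with ring A already aromatic. It sets out from phenol 8, which is condensed with commercial everninic acid F1 (2-hydroxy-4-methoxy-6-methylbenzoic acid) through its mixed trifluoroacetic anhydride F2 (trifluoroacetic anhydride, dry toluene, rt, the classical depside coupling of a chelated 2-hydroxy acid). It comes back to the route at 15.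

Step 10. The magnesium may be locked in the salicylate-type chelate of ring A so that formaldehyde transfer to C3 is slow, and prolonged heating with amine and methanol could then cleave the aryl ester or O-methoxymethylate the phenol. The fallback splits the formylation into a boron-templated ortho-hydroxymethylation and an oxidation. It sets out from 15, which with PhB(OH)2, paraformaldehyde and catalytic propionic acid in refluxing toluene should give the ring A 2-phenyl-4H-1,3,2-benzodioxaborin F3. Exchange with propane-1,3-diol releases the ring A salicyl alcohol F4, and MnO2 in CH2Cl2 oxidizes the benzylic alcohol to the aldehyde. The fallback comes back to the route at 16, which is hydrolysed with 2 M HCl in THF as in step 10 to give 17.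

Step 6. Butyllithium may add to the benzyl ester or deprotonate a benzylic position in competition with bromine–lithium exchange, and the crowded aryllithium may be protonated before it is borylated. The fallback makes the C–B bond by palladium catalysis without an organolithium. It sets out from 6, which under Miyaura borylation (bis(pinacolato)diboron, Pd(OAc)2, SPhos, KOAc, dioxane, 100 °C) should give the pinacol boronate F5. Oxidation with H2O2 in THF and aq. NaHCO3 at 0 °C brings it back to the route at 8.

**Further compounds**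

F1 | step 9 | everninic acid (2-hydroxy-4-methoxy-6-methylbenzoic acid, bought) | COc1cc(C)c(C(=O)O)c(O)c1
F2 | step 9 | 2-hydroxy-4-methoxy-6-methylbenzoic trifluoroacetic anhydride | COc1cc(C)c(C(=O)OC(=O)C(F)(F)F)c(O)c1
F3 | step 10 | benzyl 2,4-bis(benzyloxy)-3-(1,3-dioxolan-2-yl)-5-[(5-methoxy-7-methyl-2-phenyl-4H-1,3,2-benzodioxaborin-8-carbonyl)oxy]-6-methylbenzoate | COc1cc(C)c(C(=O)Oc3c(C)c(C(=O)OCc4ccccc4)c(OCc4ccccc4)c(C4OCCO4)c3OCc3ccccc3)c2c1COB(c1ccccc1)O2
F4 | step 10 | benzyl 2,4-bis(benzyloxy)-3-(1,3-dioxolan-2-yl)-5-{[2-hydroxy-3-(hydroxymethyl)-4-methoxy-6-methylbenzoyl]oxy}-6-methylbenzoate | COc1cc(C)c(C(=O)Oc2c(C)c(C(=O)OCc3ccccc3)c(OCc3ccccc3)c(C3OCCO3)c2OCc2ccccc2)c(O)c1CO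
F5 | step 6 | benzyl 2,4-bis(benzyloxy)-3-(1,3-dioxolan-2-yl)-6-methyl-5-(4,4,5,5-tetramethyl-1,3,2-dioxaborolan-2-yl)benzoate | CC1(C)OB(OC1(C)C)c1c(C)c(C(=O)OCc2ccccc2)c(OCc2ccccc2)c(C2OCCO2)c1OCc1ccccc1
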